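**Plan**

1. Retrosynthesis: after the five hydroxyls are masked as MOM ethers, the two identical ring A–CH2 bonds (C3–CH2 and C5–CH2 of the acylphloroglucinol ring A, each leading to C3 of a pyrone, rings B and C) are cut in one twofold sp2–sp3 disconnection.
2. Enabling feature: C3 and C5 of ring A each lie between two oxygen-bearing carbons (C2/C4 and C4/C6) and are the only free, strongly nucleophilic ring positions, so they map onto a 3,5-dibromide; the CH2 on pyrone C3 becomes the zinc-bearing carbon.
3. Forward, ring A: phloroglucinol is MOM-protected, acylated by ortho-lithiation and a Weinreb amide, then dibrominated.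
4. Forward, rings B and C: one pyrone is built from the silyl enol ether of pentan-3-one and malonyl dichloride, and its C3 is taken through Br, CHO, CH2OH and CH2Cl to CH2ZnCl.
5. Two equivalents of the zinc reagent are joined to the dibromide by a Negishi coupling, and acidic methanol then frees the five hydroxyls; no ring is formed after the pyrone.
6. Stereochemistry: the single (R) centre is bought with (R)-2-methylbutanoic acid and is carried through steps that neither enolize nor ionize the α-carbon.

Key step: step 13

Remark: (R)-2-methylbutanoic acid is taken as a purchasable single enantiomer (the target centre is R: acyl carbon > ethyl > methyl > H), and zinc reagent 23 is counted as a compound of the route although it is kept as a titrated THF solution containing LiCl.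

**Route**

Step 1
Reactants: 1 phloroglucinol
Product: 2 1,3,5-tris(methoxymethoxy)benzene
Conditions: MOMCl, i-Pr2NEt, CH2Cl2/DMF, 0 °C → rt
Reagents that add atoms: chloromethyl methyl ether, COCCl
Why: Threefold O-alkylation of the phenols with the reactive α-chloro ether under amine base (MOM ether formation) is standard for phloroglucinol and gives a symmetric arene whose three ring C–H positions are equivalent.

Step 2
Reactants: 3 (R)-2-methylbutanoic acid
Product: 5 (2R)-N-methoxy-N,2-dimethylbutanamide, via acylimidazole 4 (not isolated)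
Conditions: CDI, CH2Cl2, 0 °C → rt; then MeNHOMe·HCl, rt
Reagents that add atoms: N,O-dimethylhydroxylamine hydrochloride, CNOC.Cl
Why: CDI turns the acid into acylimidazole 4 without added base, and aminolysis by N,O-dimethylhydroxylamine (amide coupling) then gives the Weinreb amide under conditions in which an α-branched acid neither forms a ketene nor enolizes, so the (R) centre is retained.

Step 3
Reactants: 2 1,3,5-tris(methoxymethoxy)benzene, 5 (2R)-N-methoxy-N,2-dimethylbutanamide
Product: 8 (2R)-2-methyl-1-[2,4,6-tris(methoxymethoxy)phenyl]butan-1-one, via aryllithium 6 (not isolated), via lithium hemiaminal adduct 7 (not isolated)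
Conditions: n-BuLi, THF, 0 °C; then 5, −78 → 0 °C; aq NH4Cl
Reagents that add atoms: none
Why: Directed ortho-lithiation between two OMOM groups gives aryllithium 6, which adds once to the Weinreb amide (Weinreb ketone synthesis) to give chelated adduct 7 that collapses to the ketone only on quench, so neither over-addition nor base-mediated epimerization of the α-centre can occur.

Step 4
Reactants: 8 (2R)-2-methyl-1-[2,4,6-tris(methoxymethoxy)phenyl]butan-1-one
Product: 9 (2R)-1-[3,5-dibromo-2,4,6-tris(methoxymethoxy)phenyl]-2-methylbutan-1-one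
Conditions: NBS (2.1 equiv), MeCN, 0 °C → rt, dark
Reagents that add atoms: N-bromosuccinimide, O=C1CCC(=O)N1Br
Why: Electrophilic aromatic bromination takes place at the only two free ring positions, each ortho to two and para to one alkoxy group, while the succinimide by-product keeps the medium non-acidic so that the MOM acetals and the twisted, non-enolized ketone are left alone.

Step 5
Reactants: 10 pentan-3-one
Product: 11 3-(trimethylsilyloxy)pent-2-ene (mixture of alkene isomers)
Conditions: TMSCl, Et3N, DMF, 80 °C
Reagents that add atoms: chlorotrimethylsilane, C[Si](C)(C)Cl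
Why: Silylation of the enol of a symmetric ketone under amine/TMSCl conditions (silyl enol ether formation) has no regiochemical issue, and both alkene isomers lead to the same pyrone.

Step 6
Reactants: 11 3-(trimethylsilyloxy)pent-2-ene, 12 malonyl dichloride
Product: 14 6-ethyl-4-hydroxy-5-methyl-2H-pyran-2-one, via diketo acid chloride 13 (not isolated)
Conditions: Et2O, −78 °C → rt
Reagents that add atoms: none
Why: C-acylation of the silyl enol ether by one acid chloride gives diketo acid chloride 13, whose enol oxygen closes onto the second acid chloride (acylative lactonization), which is the established route from silyl enol ethers and malonyl dichloride to 4-hydroxy-2-pyrones.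

Step 7
Reactants: 14 6-ethyl-4-hydroxy-5-methyl-2H-pyran-2-one
Product: 15 6-ethyl-4-(methoxymethoxy)-5-methyl-2H-pyran-2-one
Conditions: MOMCl, i-Pr2NEt, CH2Cl2, 0 °C → rt
Reagents that add atoms: chloromethyl methyl ether, COCCl
Why: The acidic 4-hydroxyl of the pyrone (a vinylogous acid) is O-alkylated by MOMCl under amine base, the 4-alkoxy-2-pyrone being the usual major product of such alkylations.

Step 8
Reactants: 15 6-ethyl-4-(methoxymethoxy)-5-methyl-2H-pyran-2-one
Product: 16 3-bromo-6-ethyl-4-(methoxymethoxy)-5-methyl-2H-pyran-2-one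
Conditions: NBS, MeCN, rt, dark
Reagents that add atoms: N-bromosuccinimide, O=C1CCC(=O)N1Br
Why: Electrophilic bromination of a 4-alkoxy-2-pyrone goes to C3, the nucleophilic enol-ether carbon, and C5 is blocked here by its methyl group.

Step 9
Reactants: 16 3-bromo-6-ethyl-4-(methoxymethoxy)-5-methyl-2H-pyran-2-one
Product: 19 6-ethyl-4-(methoxymethoxy)-5-methyl-2-oxo-2H-pyran-3-carbaldehyde, via pyronylmagnesium chloride 17 (not isolated), via magnesium hemiaminal adduct 18 (not isolated)
Conditions: i-PrMgCl·LiCl, THF, −40 °C; then DMF, −40 → 0 °C; aq NH4Cl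
Reagents that add atoms: N,N-dimethylformamide, CN(C)C=O
Why: Bromine–magnesium exchange at the sp2 C3–Br bond is fast at low temperature and is helped by the neighbouring OMOM oxygen, so it should outrun deprotonation of the C5-methyl or C6-ethyl group and addition to the lactone, and the resulting Grignard reagent 17 is formylated by DMF (Bouveault aldehyde synthesis) through adduct 18.

Step 10
Reactants: 19 6-ethyl-4-(methoxymethoxy)-5-methyl-2-oxo-2H-pyran-3-carbaldehyde
Product: 20 6-ethyl-3-(hydroxymethyl)-4-(methoxymethoxy)-5-methyl-2H-pyran-2-one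
Conditions: NaBH4, CeCl3·7H2O, MeOH, −40 °C
Reagents that add atoms: none
Why: Luche reduction delivers hydride to the aldehyde carbon in a 1,2-sense, leaving the doubly activated C4 position, the lactone and the MOM acetal untouched at low temperature.

Step 11
Reactants: 20 6-ethyl-3-(hydroxymethyl)-4-(methoxymethoxy)-5-methyl-2H-pyran-2-one
Product: 22 3-(chloromethyl)-6-ethyl-4-(methoxymethoxy)-5-methyl-2H-pyran-2-one, via mesylate 21 (not isolated)
Conditions: MsCl, LiCl, 2,4,6-collidine, DMF, 0 °C; used crude
Reagents that add atoms: lithium chloride, [Li+].[Cl-]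
Why: Mesylation of the primary, benzylic-type alcohol followed by in situ SN2 displacement of mesylate 21 by chloride proceeds under buffered, non-acidic conditions that spare the MOM acetal.

Step 12
Reactants: 22 3-(chloromethyl)-6-ethyl-4-(methoxymethoxy)-5-methyl-2H-pyran-2-one
Product: 23 {[6-ethyl-4-(methoxymethoxy)-5-methyl-2-oxo-2H-pyran-3-yl]methyl}zinc chloride (THF solution, LiCl-complexed)
Conditions: Zn dust (activated with BrCH2CH2Br and TMSCl), LiCl, THF, 0 → 25 °C; titration with I2
Reagents that add atoms: zinc, [Zn]
Why: Direct oxidative insertion of zinc into the activated benzylic-type C–Cl bond is promoted by LiCl, which takes the organozinc off the metal surface, and the chloride is chosen over the bromide because it gives less Wurtz-type dimer while lactone and acetal tolerate the organozinc.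

Step 13
Reactants: 9 (2R)-1-[3,5-dibromo-2,4,6-tris(methoxymethoxy)phenyl]-2-methylbutan-1-one, 23 {[6-ethyl-4-(methoxymethoxy)-5-methyl-2-oxo-2H-pyran-3-yl]methyl}zinc chloride (two equivalents consumed, three used)
Product: 25 (2R)-1-[3,5-bis{[6-ethyl-4-(methoxymethoxy)-5-methyl-2-oxo-2H-pyran-3-yl]methyl}-2,4,6-tris(methoxymethoxy)phenyl]-2-methylbutan-1-one, via monocoupled bromide 24 (not isolated)
Conditions: Pd2(dba)3 (5 mol %), SPhos (20 mol %), 23 (3 equiv, in portions), THF, 25 → 60 °C
Reagents that add atoms: none
Why: Zerovalent palladium, formed from Pd2(dba)3 and SPhos, inserts into a C–Br bond of 9 although it lies between two OMOM-bearing carbons, because the bulky electron-rich biarylphosphine favours a monoligated, highly reactive metal centre; transmetalation from the benzylic-type zinc chloride 23 and reductive elimination from divalent palladium then give the aryl–CH2 bond, and the cycle repeats at the second bromide through monocoupled bromide 24. The closest known reaction type is the Negishi cross-coupling of benzylic zinc halides with hindered, electron-rich aryl bromides under palladium/dialkylbiarylphosphine catalysis. No ring is closed and no stereocentre is formed; the existing (R) centre next to the ketone is untouched because the organozinc halide is neither basic enough to enolize the ketone nor nucleophilic enough to add to it or to the lactones. The selectivity needed is cross-coupling at both bromides over hydrodebromination and over homocoupling of 23: the CH2–Zn carbon has no β-hydrogen, so β-hydride elimination is not available, fast reductive elimination at the crowded SPhos-bound palladium should outrun protodemetalation, and the excess of 23 added in portions covers loss to dimer. The two bromides are meta to one another and electronically equivalent, so the first benzylation adds bulk but does not deactivate the second C–Br bond.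

Step 14
Reactants: 25 (2R)-1-[3,5-bis{[6-ethyl-4-(methoxymethoxy)-5-methyl-2-oxo-2H-pyran-3-yl]methyl}-2,4,6-tris(methoxymethoxy)phenyl]-2-methylbutan-1-one
Product: 26 3,3'-{[2,4,6-trihydroxy-5-[(2R)-2-methylbutanoyl]-1,3-phenylene]bis(methylene)}bis(6-ethyl-4-hydroxy-5-methyl-2H-pyran-2-one)
Conditions: HCl (3 M in MeOH), 0 °C → rt
Reagents that add atoms: none
Why: Acid-catalysed acetal exchange with methanol (MOM ether cleavage) releases the three phenols and the two pyrone hydroxyls, and the low temperature keeps acid-promoted enolization of the ketone α-centre and cleavage of the diarylmethane-type bonds out of reach.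

**Compound list**

1 | phloroglucinol | Oc1cc(O)cc(O)c1 | starting material
2 | 1,3,5-tris(methoxymethoxy)benzene | COCOc1cc(OCOC)cc(OCOC)c1 | intermediate
3 | (R)-2-methylbutanoic acid | OC(=O)[C@H](C)CC | starting material
4 | (2R)-1-(1H-imidazol-1-yl)-2-methylbutan-1-one (acylimidazole) | O=C([C@H](C)CC)n1ccnc1 | intermediate
5 | (2R)-N-methoxy-N,2-dimethylbutanamide | CON(C)C(=O)[C@H](C)CC | intermediate
6 | [2,4,6-tris(methoxymethoxy)phenyl]lithium | COCOc1cc(OCOC)c([Li])c(OCOC)c1 | intermediate
7 | lithium (2R)-1-[methoxy(methyl)amino]-2-methyl-1-[2,4,6-tris(methoxymethoxy)phenyl]butan-1-olate (both C1 epimers) | COCOc1cc(OCOC)c(C(O[Li])(N(C)OC)[C@H](C)CC)c(OCOC)c1 | intermediate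
8 | (2R)-2-methyl-1-[2,4,6-tris(methoxymethoxy)phenyl]butan-1-one | COCOc1cc(OCOC)c(C(=O)[C@H](C)CC)c(OCOC)c1 | intermediate
9 | (2R)-1-[3,5-dibromo-2,4,6-tris(methoxymethoxy)phenyl]-2-methylbutan-1-one | COCOc1c(Br)c(OCOC)c(C(=O)[C@H](C)CC)c(OCOC)c1Br | intermediate
10 | pentan-3-one | CCC(=O)CC | starting material
11 | 3-(trimethylsilyloxy)pent-2-ene (mixture of alkene isomers) | CC=C(CC)O[Si](C)(C)C | intermediate
12 | malonyl dichloride | O=C(Cl)CC(=O)Cl | starting material
13 | 4-methyl-3,5-dioxoheptanoyl chloride (racemic at C4) | CCC(=O)C(C)C(=O)CC(=O)Cl | intermediate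
14 | 6-ethyl-4-hydroxy-5-methyl-2H-pyran-2-one | CCc1oc(=O)cc(O)c1C | intermediate
15 | 6-ethyl-4-(methoxymethoxy)-5-methyl-2H-pyran-2-one | CCc1oc(=O)cc(OCOC)c1C | intermediate
16 | 3-bromo-6-ethyl-4-(methoxymethoxy)-5-methyl-2H-pyran-2-one | CCc1oc(=O)c(Br)c(OCOC)c1C | intermediate
17 | [6-ethyl-4-(methoxymethoxy)-5-methyl-2-oxo-2H-pyran-3-yl]magnesium chloride | CCc1oc(=O)c([Mg]Cl)c(OCOC)c1C | intermediate
18 | chloromagnesium (dimethylamino)[6-ethyl-4-(methoxymethoxy)-5-methyl-2-oxo-2H-pyran-3-yl]methanolate | CCc1oc(=O)c(C(O[Mg]Cl)N(C)C)c(OCOC)c1C | intermediate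
19 | 6-ethyl-4-(methoxymethoxy)-5-methyl-2-oxo-2H-pyran-3-carbaldehyde | CCc1oc(=O)c(C=O)c(OCOC)c1C | intermediate
20 | 6-ethyl-3-(hydroxymethyl)-4-(methoxymethoxy)-5-methyl-2H-pyran-2-one | CCc1oc(=O)c(CO)c(OCOC)c1C | intermediate
21 | [6-ethyl-4-(methoxymethoxy)-5-methyl-2-oxo-2H-pyran-3-yl]methyl methanesulfonate | CCc1oc(=O)c(COS(C)(=O)=O)c(OCOC)c1C | intermediate
22 | 3-(chloromethyl)-6-ethyl-4-(methoxymethoxy)-5-methyl-2H-pyran-2-one | CCc1oc(=O)c(CCl)c(OCOC)c1C | intermediate
23 | {[6-ethyl-4-(methoxymethoxy)-5-methyl-2-oxo-2H-pyran-3-yl]methyl}zinc chloride | CCc1oc(=O)c(C[Zn]Cl)c(OCOC)c1C | intermediate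
24 | (2R)-1-[3-bromo-5-{[6-ethyl-4-(methoxymethoxy)-5-methyl-2-oxo-2H-pyran-3-yl]methyl}-2,4,6-tris(methoxymethoxy)phenyl]-2-methylbutan-1-one | COCOc1c(Br)c(OCOC)c(C(=O)[C@H](C)CC)c(OCOC)c1Cc1c(OCOC)c(C)c(CC)oc1=O | intermediate
25 | (2R)-1-[3,5-bis{[6-ethyl-4-(methoxymethoxy)-5-methyl-2-oxo-2H-pyran-3-yl]methyl}-2,4,6-tris(methoxymethoxy)phenyl]-2-methylbutan-1-one | COCOc1c(Cc2c(OCOC)c(C)c(CC)oc2=O)c(OCOC)c(C(=O)[C@H](C)CC)c(OCOC)c1Cc1c(OCOC)c(C)c(CC)oc1=O | intermediate
26 | 3,3'-{[2,4,6-trihydroxy-5-[(2R)-2-methylbutanoyl]-1,3-phenylene]bis(methylene)}bis(6-ethyl-4-hydroxy-5-methyl-2H-pyran-2-one) | CCc1oc(=O)c(Cc2c(O)c(Cc3c(O)c(C)c(CC)oc3=O)c(O)c(C(=O)[C@H](C)CC)c2O)c(O)c1C | target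

**Step count and risks**

Total step count: 14.
Longest linear sequence: 10 steps (pentan-3-one 10 to target 26, steps 5 to 14).

Steps most likely to fail:

Step 13. The coupling may stall after the first benzylation, with hydrodebromination of the remaining hindered C–Br bond or consumption of the zinc reagent by homocoupling. The fallback gives up the cross-coupling and forms the same two ring A–CH2 bonds by Mannich/Michael chemistry, setting out from ketone 8 and pyrone 14. HCl in MeOH would strip the three MOM groups of 8 to give (2R)-2-methyl-1-(2,4,6-trihydroxyphenyl)butan-1-one F1. Pyrone 14 and Eschenmoser's salt (Me2N=CH2+ I−) would give the Mannich base 3-[(dimethylamino)methyl]-6-ethyl-4-hydroxy-5-methyl-2H-pyran-2-one F2. On warming with F1, this should lose dimethylamine to 6-ethyl-5-methyl-3-methylidene-2H-pyran-2,4(3H)-dione F3. The free C3 and C5 positions of F1 would trap this Michael acceptor twice, and the route is rejoined directly at target 26.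

Step 12. Zinc insertion may be undercut by Wurtz-type dimerization on the metal surface and by loss of the labile chloromethyl pyrone through ionization or cyclization onto the neighbouring MOM acetal. The fallback replaces the zinc nucleophile by a boron one and sets out from chloride 22. Miyaura borylation (B2pin2, Pd2(dba)3, tris(4-methoxyphenyl)phosphine, KOAc, dioxane) would give 6-ethyl-4-(methoxymethoxy)-5-methyl-3-[(4,4,5,5-tetramethyl-1,3,2-dioxaborolan-2-yl)methyl]-2H-pyran-2-one F4. A twofold Suzuki–Miyaura coupling of F4 with dibromide 9 (Pd(OAc)2, SPhos, K3PO4, toluene/water) would then form the same two bonds and rejoin the route at 25.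

Step 9. The isopropyl Grignard reagent may add to the lactone, or the magnesiated pyrone may open or self-condense, in competition with clean bromine–magnesium exchange and formylation. The fallback avoids any organomagnesium species and sets out from bromide 16. Stille coupling with tributyl(vinyl)stannane (Pd(PPh3)4, toluene, heat) would give 3-ethenyl-6-ethyl-4-(methoxymethoxy)-5-methyl-2H-pyran-2-one F5. Lemieux–Johnson cleavage of the vinyl group (catalytic OsO4, NaIO4, 2,6-lutidine, dioxane/water) would then give aldehyde 19, where the route is rejoined.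

**Further compounds**

F1 | step 13 | (2R)-2-methyl-1-(2,4,6-trihydroxyphenyl)butan-1-one | O=C([C@H](C)CC)c1c(O)cc(O)cc1O
F2 | step 13 | 3-[(dimethylamino)methyl]-6-ethyl-4-hydroxy-5-methyl-2H-pyran-2-one | CCc1oc(=O)c(CN(C)C)c(O)c1C
F3 | step 13 | 6-ethyl-5-methyl-3-methylidene-2H-pyran-2,4(3H)-dione | CCC1=C(C)C(=O)C(=C)C(=O)O1
F4 | step 12 | 6-ethyl-4-(methoxymethoxy)-5-methyl-3-[(4,4,5,5-tetramethyl-1,3,2-dioxaborolan-2-yl)methyl]-2H-pyran-2-one | CCc1oc(=O)c(CB2OC(C)(C)C(C)(C)O2)c(OCOC)c1C
F5 | step 9 | 3-ethenyl-6-ethyl-4-(methoxymethoxy)-5-methyl-2H-pyran-2-one | CCc1oc(=O)c(C=C)c(OCOC)c1C
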